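# Mutafuran C by mixed Kolbe coupling of two β-oxygenated acids

## Analysis of the target

Mutafuran C (25) is a C20 chain, numbered here from the ester carbonyl C1 to the brominated carbon C20, with one ring: a tetrahydrofuran in which O1 bridges C5 and C8. Its only stereocentres are C5 (R) and C8 (S). They stand 1,4 to each other across the ring oxygen, the two arms are trans, and the ring carbons between them, C6 and C7, are bare methylenes. C8 is both an ether carbon and a propargylic carbon, attached to the C9≡C10–C11=C12 (E) enyne, and the chain ends in an (E)-bromoalkene at C19=C20. The sensitive groups are the methyl ester, the enyne and the vinyl bromide. The last two exclude hydrogenation, strong base and organometallic reagents once they are present, so they have to arrive late. The difficulty is the remote trans relationship in a ring that has no functional group to relay stereochemistry, combined with two different arms. The route rests on the C5–C6–C7–C8 unit, a 1,4-dioxygenated butane whose central C6–C7 bond joins two CH2 groups, each β to an oxygen-bearing stereocentre. Such a bond results when two β-oxygenated carboxylic acids lose CO2 and their radicals combine, and each acid is the reduction product of a β-keto ester.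

## Retrosynthetic reasoning

**C10–C11.** The bond between the alkyne carbon C10 and the alkene carbon C11 is cut first, giving the terminal alkyne 21 and the symmetrical (1E,9E)-dibromodiene 24. This removes the enyne and the vinyl bromide in one operation. The C10 partner is symmetrical, so its two ends need no differentiation beyond the use of an excess. The forward Sonogashira coupling must react once and keep both alkene geometries. 24 goes back to deca-1,9-diyne 22 by twofold hydrozirconation and bromination.

**C10–Si.** Alkyne 21 comes from the silyl-capped alkyne 20. The triisopropylsilyl cap keeps the alkyne inert towards base, electrolysis and mesylation and is removed only before the coupling.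

**O1–C8.** The ring is opened at the ether bond to the propargylic carbon, leading to the acetoxy mesylate 18, which closes through the hydroxy mesylate 19. This bond is chosen over O1–C5 for two reasons. The propargylic carbon is the better SN2 electrophile, and O5 can stay acylated until the closing step, so a free 5-hydroxy methyl ester never has time to lactonise onto C1. The closure inverts C8, so C8 must be made as 8R in the open chain, while C5 keeps its configuration. 18 comes from alcohol 17 and this from 16, in which O8 carries a silyl group and O5 an acetate so that only O8 is activated.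

**C6–C7.** The central bond of 16 is cut into the acids 7 and 15. It divides the chain into two pieces of similar size with one stereocentre each. A polar disconnection here would need a carbanion β to oxygen, which eliminates, whereas a β-oxygenated primary radical is stable. The forward Kolbe electrolysis has to give the cross-product without touching either stereocentre or the protecting groups.

**Acid 7.** 7 goes back through its tert-butyl ester 6 and alcohol 5 to the β-keto ester 4. The C5 stereocentre is set by asymmetric hydrogenation, and the tert-butyl ester is released by acid beside the methyl ester and the acetate. 4 is cut at the ketone–methylene bond into acid chloride 1 and Meldrum's acid 2, via the acyl derivative 3.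

**Acid 15.** 15 goes back through ester 14 and alcohol 13 to the ynone 12, whose asymmetric transfer hydrogenation sets C8. 12 is the oxidation product of the racemic aldol 11, made from ethyl acetate 8 and the ynal 9 (C7–C8 bond).

## Alternatives that were turned down

**Alternative 1:** This route cuts one ring C–O bond and takes both arms back to hydroxymethyl groups, starting from meso-1,2:5,6-diepoxyhexane A1. An epoxide hydrolase adds water to the terminal carbon of the (S)-oxirane only. The new secondary hydroxyl then opens the (R)-oxirane at its internal carbon with inversion (5-exo), giving [(2S,5S)-tetrahydrofuran-2,5-diyl]dimethanol A2.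
- For: the ring, both stereocentres and the trans relationship arise in one catalytic step from an achiral C6 compound. On this point it is stronger than the chosen route.
- Against: A1 must be freed from its chiral diastereomer, and a suitable enzyme must be at hand. A2 is C2-symmetric, so its two arms are homotopic and can only be told apart by a statistical mono-protection. One arm then needs three more carbons. The other must pass through an α-alkoxy aldehyde, which can epimerise at C8, on the way to the alkyne.
- Comparison: about nine or ten steps follow the key step. The chosen route builds the two different arms into the two acids from the start, at the price of a statistical coupling.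

**Alternative 2:** This route forms O1–C5 and C5–C4 together from the diazoketone (4S)-4-(allyloxy)-5-[(tert-butyldiphenylsilyl)oxy]-1-diazopentan-2-one A3. Cu(acac)2 (divalent copper) gives a carbenoid that is attacked by the allyl ether oxygen. The resulting five-membered oxonium ylide shifts allyl from oxygen to carbon by a [2,3]-sigmatropic rearrangement, giving the trans ketone (2R,5S)-2-allyl-5-{[(tert-butyldiphenylsilyl)oxy]methyl}dihydrofuran-3(2H)-one A4.
- For: a well-behaved reaction class with high trans selectivity from one chiral-pool stereocentre. Its ring-forming diastereocontrol is better established than the cross-selectivity of an electrolysis.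
- Against: A4 carries a ketone at C6 that the target lacks, and its removal costs about three steps. The allyl group must gain one carbon and be saturated before any alkyne is present. The silyloxymethyl arm must again pass through an epimerisable aldehyde.
- Comparison: the sequence is long and linear. The chosen route creates C6 and C7 directly as methylenes.

**Alternative 3:** This route forms O1–C5 and C4–C3 from the alkenol (3S)-1-(triisopropylsilyl)hept-6-en-1-yn-3-ol A5 and an acrylate ester. Under O2 with Co(modp)2 (divalent cobalt; modp = 1-morpholinocarbamoyl-4,4-dimethylpentane-1,3-dionate) the hydroxyl adds to the internal alkene carbon and closes the ring. The exocyclic C4 radical adds to the acrylate, and a cyclohexadiene donor supplies hydrogen. The product is methyl 4-[(2R,5S)-5-[(triisopropylsilyl)ethynyl]tetrahydrofuran-2-yl]butanoate A6, the same compound as 20.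
- For: it is clearly the shortest route. A5 needs two or three steps, A6 one, and two more reach 25.
- Against: C5 is set under substrate control by the C8 substituent, and a slim alkynyl group is the weakest case for that control. The C4 radical can also take hydrogen directly, telomerise with acrylate or be trapped by O2.
- Comparison: the chosen route is longer, but it has two independently catalyst-controlled stereocentres and a stereospecific ring closure. The C5/C8 relationship therefore does not depend on a conformational preference.

Key step: step 11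

Assumption: the name is read as mutafuran C, and the SMILES string is taken as the definition of the target (5R,8S, trans ring).

## Route

Step 1
Reactants: 1 methyl 5-chloro-5-oxopentanoate; 2 Meldrum's acid (2,2-dimethyl-1,3-dioxane-4,6-dione)
Product: 3 methyl 5-(2,2-dimethyl-4,6-dioxo-1,3-dioxan-5-ylidene)-5-hydroxypentanoate (acyl Meldrum's acid, enol form)
Conditions: pyridine (2.2 equiv), CH2Cl2, 0 °C to rt; 1 M HCl wash
Reagents that add atoms: none
Why: C-acylation of the doubly activated methylene of Meldrum's acid by an acid chloride is the standard entry to β-keto esters; the methyl ester is not touched.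

Step 2
Reactants: 3 acyl Meldrum's acid
Product: 4 1-tert-butyl 7-methyl 3-oxoheptanedioate
Conditions: t-BuOH (3 equiv), toluene, 90 °C
Reagents that add atoms: tert-butanol, CC(C)(C)O
Why: Thermal fragmentation of the acyl Meldrum's acid gives an acylketene with loss of acetone and CO2, and the alcohol traps it as the β-keto ester (acyl Meldrum's acid alcoholysis).

Step 3
Reactants: 4 1-tert-butyl 7-methyl 3-oxoheptanedioate
Product: 5 1-tert-butyl 7-methyl (3R)-3-hydroxyheptanedioate
Conditions: H2 (4 bar), RuCl2[(R)-BINAP] (0.5 mol%, divalent ruthenium), MeOH, 45 °C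
Reagents that add atoms: none
Why: Noyori asymmetric hydrogenation of a β-keto ester through the ester-chelated ruthenium hydride; the (R)-ligand should give the 3R alcohol as it does with simple 3-oxoalkanoates, and the crude product is acetylated at once because the free 5-hydroxy methyl ester can lactonise.

Step 4
Reactants: 5 1-tert-butyl 7-methyl (3R)-3-hydroxyheptanedioate
Product: 6 1-tert-butyl 7-methyl (3R)-3-acetoxyheptanedioate
Conditions: Ac2O, pyridine, DMAP (cat.), CH2Cl2, 0 °C to rt
Reagents that add atoms: acetic anhydride, CC(=O)OC(C)=O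
Why: Nucleophile-catalysed acylation of a secondary alcohol; the C–O bond of the stereocentre is not broken, and mild conditions avoid β-elimination.

Step 5
Reactants: 6 1-tert-butyl 7-methyl (3R)-3-acetoxyheptanedioate
Product: 7 (3R)-3-acetoxy-7-methoxy-7-oxoheptanoic acid
Conditions: CF3CO2H/CH2Cl2 (1:4), 0 °C to rt
Reagents that add atoms: none
Why: Acidolysis of a tert-butyl ester by loss of the tert-butyl cation as isobutene; methyl ester and acetate are stable to anhydrous acid.

Step 6
Reactants: 8 ethyl acetate; 9 3-(triisopropylsilyl)propynal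
Product: 11 ethyl 3-hydroxy-5-(triisopropylsilyl)pent-4-ynoate (racemate), via ethyl acetate lithium enolate 10 (not isolated)
Conditions: LiN(iPr)2, THF, −78 °C; then 9; AcOH quench at −78 °C
Reagents that add atoms: none
Why: Acetate aldol addition of a lithium ester enolate to an aldehyde that has no α-hydrogen; only 1,2-addition is expected, and the racemate is acceptable because the carbinol is oxidised next.

Step 7
Reactants: 11 ethyl 3-hydroxy-5-(triisopropylsilyl)pent-4-ynoate
Product: 12 ethyl 3-oxo-5-(triisopropylsilyl)pent-4-ynoate
Conditions: Dess–Martin periodinane, CH2Cl2, 0 °C to rt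
Reagents that add atoms: none
Why: Dess–Martin oxidation of a β-hydroxy ester to the β-keto ester under neutral, non-nucleophilic conditions; the bulky silyl group shields the ynone β-carbon from conjugate addition.

Step 8
Reactants: 12 ethyl 3-oxo-5-(triisopropylsilyl)pent-4-ynoate
Product: 13 ethyl (3R)-3-hydroxy-5-(triisopropylsilyl)pent-4-ynoate
Conditions: RuCl[(R,R)-TsDPEN](p-cymene) (1 mol%, divalent ruthenium), HCO2H/Et3N (5:2), CH2Cl2, rt
Reagents that add atoms: none
Why: Noyori asymmetric transfer hydrogenation of an alkynyl ketone; the alkyne takes the place next to the arene ligand that an aryl group takes in aryl ketones, so the (R,R)-catalyst should deliver hydride to the face that gives the 3R propargylic alcohol, and the acidic formate medium keeps the enolisable 1,3-dicarbonyl system from side reactions.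

Step 9
Reactants: 13 ethyl (3R)-3-hydroxy-5-(triisopropylsilyl)pent-4-ynoate
Product: 14 ethyl (3R)-3-[(tert-butyldimethylsilyl)oxy]-5-(triisopropylsilyl)pent-4-ynoate
Conditions: TBSCl, imidazole, DMF, rt
Reagents that add atoms: tert-butyldimethylsilyl chloride, CC(C)(C)[Si](C)(C)Cl
Why: Standard silylation of a secondary propargylic alcohol; the stereocentre is not involved.

Step 10
Reactants: 14 ethyl (3R)-3-[(tert-butyldimethylsilyl)oxy]-5-(triisopropylsilyl)pent-4-ynoate
Product: 15 (3R)-3-[(tert-butyldimethylsilyl)oxy]-5-(triisopropylsilyl)pent-4-ynoic acid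
Conditions: LiOH (2 equiv), THF/H2O (3:1), 0 °C to rt; then 1 M HCl to pH 3 at 0 °C
Reagents that add atoms: lithium hydroxide, [Li+].[OH-]
Why: Ester saponification; low temperature keeps β-elimination of silanolate slow, and the secondary TBS ether and the silylalkyne are stable to cold aqueous hydroxide.

Step 11
Reactants: 7 (3R)-3-acetoxy-7-methoxy-7-oxoheptanoic acid; 15 (3R)-3-[(tert-butyldimethylsilyl)oxy]-5-(triisopropylsilyl)pent-4-ynoic acid
Product: 16 methyl (5R,8R)-5-acetoxy-8-[(tert-butyldimethylsilyl)oxy]-10-(triisopropylsilyl)dec-9-ynoate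
Conditions: Pt anode and Pt cathode, undivided cell, 7 (3 equiv), 15 (1 equiv), NaOMe (5 mol% of total acid), MeOH, constant current about 200 mA cm−2, 15–20 °C, about 1.5 F per mol of acid
Reagents that add atoms: none
Why: Both carboxylates are discharged at the platinum anode to acyloxy radicals that lose CO2, giving the primary C6 radical from 7 and the primary C7 radical from 15; at high current density these build up in a thin layer at the electrode and combine there, while protons are reduced at the cathode. The closest known reaction type is the mixed Kolbe electrolysis of β-acyloxy and β-alkoxy carboxylic acids to protected 1,4-diols. No ring is closed and no stereocentre is formed: C5 and C8 lie next to the radical centres but are not part of them, so the configurations from steps 3 and 8 are carried through. The selectivity needed is cross- over homo-coupling, which is statistical; the threefold excess of the more accessible acid 7 should send most radicals from 15 into 16, and the two symmetrical dimers (a polar bis-acetate diester and an apolar bis-silyl ether) should separate readily from 16 on silica. The second requirement is radical combination and not further oxidation to a cation; primary radicals with an electron-withdrawing β-oxygen are hard to oxidise, and 1,2-acyloxy shift or attack on the silylalkyne are slow compared with combination at the electrode. The weakly acidic methanol should leave acetate, methyl ester, TBS ether and silylalkyne intact if the current is stopped before the solution turns basic.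

Step 12
Reactants: 16 methyl (5R,8R)-5-acetoxy-8-[(tert-butyldimethylsilyl)oxy]-10-(triisopropylsilyl)dec-9-ynoate
Product: 17 methyl (5R,8R)-5-acetoxy-8-hydroxy-10-(triisopropylsilyl)dec-9-ynoate
Conditions: HF·pyridine, pyridine, THF, 0 °C to rt
Reagents that add atoms: none
Why: Fluoride cleavage of the O–Si bond under buffered acidic conditions; the C–Si bond of the silylalkyne and the acetate are stable here, whereas basic fluoride would attack both.

Step 13
Reactants: 17 methyl (5R,8R)-5-acetoxy-8-hydroxy-10-(triisopropylsilyl)dec-9-ynoate
Product: 18 methyl (5R,8R)-5-acetoxy-8-[(methylsulfonyl)oxy]-10-(triisopropylsilyl)dec-9-ynoate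
Conditions: MsCl, Et3N, CH2Cl2, −20 to 0 °C
Reagents that add atoms: methanesulfonyl chloride, CS(=O)(=O)Cl
Why: Sulfonylation of the only free hydroxyl with retention at C8; the propargylic mesylate is used crude and cold.

Step 14
Reactants: 18 methyl (5R,8R)-5-acetoxy-8-[(methylsulfonyl)oxy]-10-(triisopropylsilyl)dec-9-ynoate
Product: 20 methyl 4-[(2R,5S)-5-[(triisopropylsilyl)ethynyl]tetrahydrofuran-2-yl]butanoate, via hydroxy mesylate 19 (not isolated)
Conditions: K2CO3 (3 equiv), MeOH, 0 °C to rt
Reagents that add atoms: none
Why: Methanolysis removes the acetate, and the freed C5 oxygen displaces the propargylic mesylate in a 5-exo-tet intramolecular Williamson etherification with inversion at C8 (8R to 8S) and retention at C5, which gives the trans ring; methanol leaves the methyl ester unchanged and the triisopropylsilyl alkyne resists carbonate.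

Step 15
Reactants: 20 methyl 4-[(2R,5S)-5-[(triisopropylsilyl)ethynyl]tetrahydrofuran-2-yl]butanoate
Product: 21 methyl 4-[(2R,5S)-5-ethynyltetrahydrofuran-2-yl]butanoate
Conditions: Bu4NF (1.2 equiv), THF, 0 °C
Reagents that add atoms: none
Why: Fluoride-induced protodesilylation of a silylalkyne; short contact at 0 °C spares the methyl ester, and C8 has no acidic hydrogen that fluoride could remove.

Step 16
Reactants: 22 deca-1,9-diyne
Product: 24 (1E,9E)-1,10-dibromodeca-1,9-diene, via bis(alkenylzirconocene) 23 (not isolated)
Conditions: Cp2Zr(H)Cl (2.4 equiv, tetravalent zirconium), THF, rt; then N-bromosuccinimide (2.4 equiv), 0 °C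
Reagents that add atoms: N-bromosuccinimide, O=C1CCC(=O)N1Br
Why: Hydrozirconation adds Zr–H syn across each terminal alkyne with zirconium at the terminal carbon, and bromination cleaves the C–Zr bond with retention, so both alkenes should be E.

Step 17
Reactants: 21 methyl 4-[(2R,5S)-5-ethynyltetrahydrofuran-2-yl]butanoate; 24 (1E,9E)-1,10-dibromodeca-1,9-diene (4 equiv)
Product: 25 mutafuran C, methyl 4-[(2R,5S)-5-[(3E,11E)-12-bromododeca-3,11-dien-1-yn-1-yl]tetrahydrofuran-2-yl]butanoate
Conditions: Pd(PPh3)4 (5 mol%, zerovalent palladium), CuI (10 mol%, monovalent copper), iPr2NH, THF, rt, degassed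
Reagents that add atoms: none
Why: Sonogashira coupling of a terminal alkyne with a vinyl bromide proceeds with retention of alkene geometry; the excess of the symmetrical dibromide favours single coupling and leaves the second C–Br bond as the C19=C20 bromoalkene, and unreacted 24 is recovered.

## Compound list

1 | methyl 5-chloro-5-oxopentanoate | COC(=O)CCCC(Cl)=O | starting material
2 | Meldrum's acid | CC1(C)OC(=O)CC(=O)O1 | starting material
3 | methyl 5-(2,2-dimethyl-4,6-dioxo-1,3-dioxan-5-ylidene)-5-hydroxypentanoate | COC(=O)CCCC(O)=C1C(=O)OC(C)(C)OC1=O | intermediate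
4 | 1-tert-butyl 7-methyl 3-oxoheptanedioate | COC(=O)CCCC(=O)CC(=O)OC(C)(C)C | intermediate
5 | 1-tert-butyl 7-methyl (3R)-3-hydroxyheptanedioate | COC(=O)CCC[C@@H](O)CC(=O)OC(C)(C)C | intermediate
6 | 1-tert-butyl 7-methyl (3R)-3-acetoxyheptanedioate | COC(=O)CCC[C@@H](OC(C)=O)CC(=O)OC(C)(C)C | intermediate
7 | (3R)-3-acetoxy-7-methoxy-7-oxoheptanoic acid | COC(=O)CCC[C@@H](OC(C)=O)CC(=O)O | intermediate
8 | ethyl acetate | CCOC(C)=O | starting material
9 | 3-(triisopropylsilyl)propynal | O=CC#C[Si](C(C)C)(C(C)C)C(C)C | starting material
10 | lithium 1-ethoxyethen-1-olate (lithium enolate of ethyl acetate) | [Li]OC(=C)OCC | intermediate (not isolated)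
11 | ethyl 3-hydroxy-5-(triisopropylsilyl)pent-4-ynoate (racemate) | CCOC(=O)CC(O)C#C[Si](C(C)C)(C(C)C)C(C)C | intermediate
12 | ethyl 3-oxo-5-(triisopropylsilyl)pent-4-ynoate | CCOC(=O)CC(=O)C#C[Si](C(C)C)(C(C)C)C(C)C | intermediate
13 | ethyl (3R)-3-hydroxy-5-(triisopropylsilyl)pent-4-ynoate | CCOC(=O)C[C@H](C#C[Si](C(C)C)(C(C)C)C(C)C)O | intermediate
14 | ethyl (3R)-3-[(tert-butyldimethylsilyl)oxy]-5-(triisopropylsilyl)pent-4-ynoate | CCOC(=O)C[C@H](C#C[Si](C(C)C)(C(C)C)C(C)C)O[Si](C)(C)C(C)(C)C | intermediate
15 | (3R)-3-[(tert-butyldimethylsilyl)oxy]-5-(triisopropylsilyl)pent-4-ynoic acid | OC(=O)C[C@H](C#C[Si](C(C)C)(C(C)C)C(C)C)O[Si](C)(C)C(C)(C)C | intermediate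
16 | methyl (5R,8R)-5-acetoxy-8-[(tert-butyldimethylsilyl)oxy]-10-(triisopropylsilyl)dec-9-ynoate | COC(=O)CCC[C@@H](OC(C)=O)CC[C@H](C#C[Si](C(C)C)(C(C)C)C(C)C)O[Si](C)(C)C(C)(C)C | intermediate
17 | methyl (5R,8R)-5-acetoxy-8-hydroxy-10-(triisopropylsilyl)dec-9-ynoate | COC(=O)CCC[C@@H](OC(C)=O)CC[C@H](C#C[Si](C(C)C)(C(C)C)C(C)C)O | intermediate
18 | methyl (5R,8R)-5-acetoxy-8-[(methylsulfonyl)oxy]-10-(triisopropylsilyl)dec-9-ynoate | COC(=O)CCC[C@@H](OC(C)=O)CC[C@H](C#C[Si](C(C)C)(C(C)C)C(C)C)OS(C)(=O)=O | intermediate
19 | methyl (5R,8R)-5-hydroxy-8-[(methylsulfonyl)oxy]-10-(triisopropylsilyl)dec-9-ynoate | COC(=O)CCC[C@@H](O)CC[C@H](C#C[Si](C(C)C)(C(C)C)C(C)C)OS(C)(=O)=O | intermediate (not isolated)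
20 | methyl 4-[(2R,5S)-5-[(triisopropylsilyl)ethynyl]tetrahydrofuran-2-yl]butanoate | COC(=O)CCC[C@@H]1CC[C@@H](C#C[Si](C(C)C)(C(C)C)C(C)C)O1 | intermediate
21 | methyl 4-[(2R,5S)-5-ethynyltetrahydrofuran-2-yl]butanoate | COC(=O)CCC[C@@H]1CC[C@@H](C#C)O1 | intermediate
22 | deca-1,9-diyne | C#CCCCCCCC#C | starting material
23 | (1E,9E)-deca-1,9-diene-1,10-diylbis[chlorobis(cyclopentadienyl)zirconium] | Cl[Zr](C1C=CC=C1)(C1C=CC=C1)/C=C/CCCCCC/C=C/[Zr](Cl)(C1C=CC=C1)C1C=CC=C1 | intermediate (not isolated)
24 | (1E,9E)-1,10-dibromodeca-1,9-diene | Br/C=C/CCCCCC/C=C/Br | intermediate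
25 | mutafuran C, methyl 4-[(2R,5S)-5-[(3E,11E)-12-bromododeca-3,11-dien-1-yn-1-yl]tetrahydrofuran-2-yl]butanoate | COC(=O)CCC[C@@H]1CC[C@@H](C#C/C=C/CCCCCC/C=C/Br)O1 | target

## Step count and least certain steps

Total step count: 17 (five for each acid, the coupling, four to the ring alkyne, one for the dibromide, the final coupling). Longest linear sequence: 11 steps (steps 1–5 or 6–10, then 11–15 and 17).

**Step 11 (key step).**
- What may go wrong: homo-coupling may consume too much of 15. The radicals may be oxidised further to cations and end as methyl ethers or alkenes. The lipophilic silyl acid may foul the anode. The TBS ether may slowly be lost in the methanolic electrolyte.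
- Fallback: it sets out from 7 and returns at 17, replacing the decarboxylative coupling by a one-carbon homologation and an alkynylation.
  - 7 is converted with (COCl)2 into methyl (5R)-5-acetoxy-7-chloro-7-oxoheptanoate F1.
  - Diazomethane turns F1 into methyl (5R)-5-acetoxy-8-diazo-7-oxooctanoate F2.
  - Wolff rearrangement under irradiation in aqueous THF (Arndt–Eistert homologation, neutral so that the β-acetoxy ketone does not eliminate) gives (4R)-4-acetoxy-8-methoxy-8-oxooctanoic acid F3, in which the former carboxyl carbon is C7.
  - Its chloride, methyl (5R)-5-acetoxy-8-chloro-8-oxooctanoate F4, is coupled with (triisopropylsilyl)acetylene [PdCl2(PPh3)2 (divalent palladium), CuI, Et3N; acyl Sonogashira] to the ynone methyl (5R)-5-acetoxy-8-oxo-10-(triisopropylsilyl)dec-9-ynoate F5.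
  - Transfer hydrogenation of F5 with RuCl[(R,R)-TsDPEN](p-cymene) should give 17 directly.

**Step 14.**
- What may go wrong: methanol or methoxide may attack the propargylic mesylate before the acetate is cleaved. Ionisation at C8 may erode the inversion and give some cis ring. The transient 5-hydroxy ester may lactonise.
- Fallback: it sets out from the ketones 4 and 12 and returns at 21, with the roles of the two oxygens exchanged so that an unactivated secondary mesylate at C5 is displaced by the C8 alkoxide in an aprotic medium.
  - Step 3 with RuCl2[(S)-BINAP] gives 1-tert-butyl 7-methyl (3S)-3-hydroxyheptanedioate F6.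
  - Steps 4 and 5 give 1-tert-butyl 7-methyl (3S)-3-acetoxyheptanedioate F7 and (3S)-3-acetoxy-7-methoxy-7-oxoheptanoic acid F8.
  - Step 8 with RuCl[(S,S)-TsDPEN](p-cymene) gives ethyl (3S)-3-hydroxy-5-(triisopropylsilyl)pent-4-ynoate F9.
  - Steps 9 and 10 give ethyl (3S)-3-[(tert-butyldimethylsilyl)oxy]-5-(triisopropylsilyl)pent-4-ynoate F10 and (3S)-3-[(tert-butyldimethylsilyl)oxy]-5-(triisopropylsilyl)pent-4-ynoic acid F11.
  - Electrolysis of F8 with F11 as in step 11 gives methyl (5S,8S)-5-acetoxy-8-[(tert-butyldimethylsilyl)oxy]-10-(triisopropylsilyl)dec-9-ynoate F12.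
  - K2CO3 in MeOH gives methyl (5S,8S)-8-[(tert-butyldimethylsilyl)oxy]-5-hydroxy-10-(triisopropylsilyl)dec-9-ynoate F13, which is mesylated without delay to methyl (5S,8S)-8-[(tert-butyldimethylsilyl)oxy]-5-[(methylsulfonyl)oxy]-10-(triisopropylsilyl)dec-9-ynoate F14.
  - Bu4NF in THF removes both silyl groups from F14, and the C8 alkoxide closes the ring with inversion at C5 to give 21.

**Step 8.**
- What may go wrong: the substrate is a largely enolised 1,3-dicarbonyl compound. Binding of the enol to the ruthenium amide may slow turnover. The ester may compete with the alkyne for the position next to the arene ligand and lower the enantioselectivity. Formate or amine may add to the ynone.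
- Fallback: it sets out from 9 and returns at 15, setting C8 during C–C bond formation instead of by reduction.
  - The chlorotitanium enolate of (4S)-3-acetyl-4-benzyl-1,3-thiazolidine-2-thione (TiCl4, iPr2NEt, CH2Cl2, −78 °C) is added to 9.
  - The sulfur-chelated chair transition state should favour (4S)-4-benzyl-3-[(3R)-3-hydroxy-5-(triisopropylsilyl)pent-4-ynoyl]-1,3-thiazolidine-2-thione F15. The minor diastereomer is removed by chromatography, and the configuration is confirmed by correlation with 13.
  - Silylation (TBSOTf, 2,6-lutidine) gives (4S)-4-benzyl-3-[(3R)-3-[(tert-butyldimethylsilyl)oxy]-5-(triisopropylsilyl)pent-4-ynoyl]-1,3-thiazolidine-2-thione F16.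
  - LiOH in aqueous THF at 0 °C releases 15 and the auxiliary.

## Further compounds

F1 | step 11 | methyl (5R)-5-acetoxy-7-chloro-7-oxoheptanoate | COC(=O)CCC[C@@H](OC(C)=O)CC(Cl)=O
F2 | step 11 | methyl (5R)-5-acetoxy-8-diazo-7-oxooctanoate | COC(=O)CCC[C@@H](OC(C)=O)CC(=O)C=[N+]=[N-]
F3 | step 11 | (4R)-4-acetoxy-8-methoxy-8-oxooctanoic acid | COC(=O)CCC[C@@H](OC(C)=O)CCC(=O)O
F4 | step 11 | methyl (5R)-5-acetoxy-8-chloro-8-oxooctanoate | COC(=O)CCC[C@@H](OC(C)=O)CCC(Cl)=O
F5 | step 11 | methyl (5R)-5-acetoxy-8-oxo-10-(triisopropylsilyl)dec-9-ynoate | COC(=O)CCC[C@@H](OC(C)=O)CCC(=O)C#C[Si](C(C)C)(C(C)C)C(C)C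
F6 | step 14 | 1-tert-butyl 7-methyl (3S)-3-hydroxyheptanedioate | COC(=O)CCC[C@H](O)CC(=O)OC(C)(C)C
F7 | step 14 | 1-tert-butyl 7-methyl (3S)-3-acetoxyheptanedioate | COC(=O)CCC[C@H](OC(C)=O)CC(=O)OC(C)(C)C
F8 | step 14 | (3S)-3-acetoxy-7-methoxy-7-oxoheptanoic acid | COC(=O)CCC[C@H](OC(C)=O)CC(=O)O
F9 | step 14 | ethyl (3S)-3-hydroxy-5-(triisopropylsilyl)pent-4-ynoate | CCOC(=O)C[C@@H](C#C[Si](C(C)C)(C(C)C)C(C)C)O
F10 | step 14 | ethyl (3S)-3-[(tert-butyldimethylsilyl)oxy]-5-(triisopropylsilyl)pent-4-ynoate | CCOC(=O)C[C@@H](C#C[Si](C(C)C)(C(C)C)C(C)C)O[Si](C)(C)C(C)(C)C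
F11 | step 14 | (3S)-3-[(tert-butyldimethylsilyl)oxy]-5-(triisopropylsilyl)pent-4-ynoic acid | OC(=O)C[C@@H](C#C[Si](C(C)C)(C(C)C)C(C)C)O[Si](C)(C)C(C)(C)C
F12 | step 14 | methyl (5S,8S)-5-acetoxy-8-[(tert-butyldimethylsilyl)oxy]-10-(triisopropylsilyl)dec-9-ynoate | COC(=O)CCC[C@H](OC(C)=O)CC[C@@H](C#C[Si](C(C)C)(C(C)C)C(C)C)O[Si](C)(C)C(C)(C)C
F13 | step 14 | methyl (5S,8S)-8-[(tert-butyldimethylsilyl)oxy]-5-hydroxy-10-(triisopropylsilyl)dec-9-ynoate | COC(=O)CCC[C@H](O)CC[C@@H](C#C[Si](C(C)C)(C(C)C)C(C)C)O[Si](C)(C)C(C)(C)C
F14 | step 14 | methyl (5S,8S)-8-[(tert-butyldimethylsilyl)oxy]-5-[(methylsulfonyl)oxy]-10-(triisopropylsilyl)dec-9-ynoate | COC(=O)CCC[C@H](OS(C)(=O)=O)CC[C@@H](C#C[Si](C(C)C)(C(C)C)C(C)C)O[Si](C)(C)C(C)(C)C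
F15 | step 8 | (4S)-4-benzyl-3-[(3R)-3-hydroxy-5-(triisopropylsilyl)pent-4-ynoyl]-1,3-thiazolidine-2-thione | O=C(C[C@H](C#C[Si](C(C)C)(C(C)C)C(C)C)O)N1[C@@H](Cc2ccccc2)CSC1=S
F16 | step 8 | (4S)-4-benzyl-3-[(3R)-3-[(tert-butyldimethylsilyl)oxy]-5-(triisopropylsilyl)pent-4-ynoyl]-1,3-thiazolidine-2-thione | O=C(C[C@H](C#C[Si](C(C)C)(C(C)C)C(C)C)O[Si](C)(C)C(C)(C)C)N1[C@@H](Cc2ccccc2)CSC1=S
A1 | alternative 1 | meso-1,2:5,6-diepoxyhexane, (2R,2'S)-2,2'-(ethane-1,2-diyl)bis(oxirane) | C1O[C@H]1CC[C@@H]1CO1
A2 | alternative 1 | [(2S,5S)-tetrahydrofuran-2,5-diyl]dimethanol | OC[C@@H]1CC[C@@H](CO)O1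
A3 | alternative 2 | (4S)-4-(allyloxy)-5-[(tert-butyldiphenylsilyl)oxy]-1-diazopentan-2-one | [N-]=[N+]=CC(=O)C[C@@H](CO[Si](c1ccccc1)(c1ccccc1)C(C)(C)C)OCC=C
A4 | alternative 2 | (2R,5S)-2-allyl-5-{[(tert-butyldiphenylsilyl)oxy]methyl}dihydrofuran-3(2H)-one | C=CC[C@@H]1C(=O)C[C@@H](CO[Si](c2ccccc2)(c2ccccc2)C(C)(C)C)O1
A5 | alternative 3 | (3S)-1-(triisopropylsilyl)hept-6-en-1-yn-3-ol | C=CCC[C@@H](C#C[Si](C(C)C)(C(C)C)C(C)C)O
A6 | alternative 3 | methyl 4-[(2R,5S)-5-[(triisopropylsilyl)ethynyl]tetrahydrofuran-2-yl]butanoate | COC(=O)CCC[C@@H]1CC[C@@H](C#C[Si](C(C)C)(C(C)C)C(C)C)O1
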